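The C6–OMe and C8–OMe bonds of ring A are disconnected, so the whole C15 flavonol skeleton comes from kaempferol. The key step exploits the fact that C6 and C8 are the only unsubstituted carbons of ring A and each sits between two oxygen-bearing carbons (C5/C7 and C7/C8a). They are brominated selectively, and one CuBr-mediated reaction with NaOMe then exchanges both bromines for methoxy groups, completing the pentaoxygenated ring A. The precursor is 6,8-dibromo-7-O-methylkaempferol carrying benzyl ethers at O3 and O4' and a free, chelated 5-OH; hydrogenolysis afterwards releases the target.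

Key step: step 7

Remark: flavone numbering is used throughout (O1, C2, C3, C4, C4a, C5–C8, C8a; ring B positions primed), and the chelated 5-OH is assumed to pass through benzylation, bromination and methoxylation unprotected.

Step 1
Reactants: 1 kaempferol; 2 acetic anhydride
Product: 3 3,5,7-triacetoxy-2-(4-acetoxyphenyl)-4H-chromen-4-one (kaempferol tetraacetate)
Conditions: Ac2O (excess), pyridine, 70 °C
Reagents that add atoms: acetic anhydride, CC(=O)OC(C)=O
Why: Exhaustive O-acylation (nucleophilic acyl substitution with pyridine as base and acyl-transfer catalyst) esterifies all four hydroxyls, gentle heating being enough to bring in the hydrogen-bonded 5-OH.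

Step 2
Reactants: 3 kaempferol tetraacetate
Product: 4 3,5-diacetoxy-2-(4-acetoxyphenyl)-7-hydroxy-4H-chromen-4-one (kaempferol 3,5,4'-triacetate)
Conditions: PhSH (1.2 equiv), imidazole (0.3 equiv), NMP, 0 °C
Reagents that add atoms: none
Why: Regioselective thiolysis (acyl transfer to thiolate) should remove the 7-acetate first, because the 7-phenoxide, conjugated through ring A with the C4 carbonyl, is the best leaving group among the four esters.

Step 3
Reactants: 4 kaempferol 3,5,4'-triacetate; 5 iodomethane
Product: 6 3,5-diacetoxy-2-(4-acetoxyphenyl)-7-methoxy-4H-chromen-4-one (rhamnocitrin triacetate)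
Conditions: MeI (1.5 equiv), K2CO3 (1.2 equiv), dry acetone, rt
Reagents that add atoms: iodomethane, CI
Why: Williamson ether synthesis on the only free phenol; the other three oxygens are blocked as acetates, which should survive anhydrous carbonate at room temperature.

Step 4
Reactants: 6 rhamnocitrin triacetate
Product: 7 3,5-dihydroxy-2-(4-hydroxyphenyl)-7-methoxy-4H-chromen-4-one (rhamnocitrin, 7-O-methylkaempferol)
Conditions: 6 M aq. HCl, MeCN, reflux
Reagents that add atoms: none
Why: Acid-catalysed ester hydrolysis cleaves the three aryl and enol acetates, while the aryl methyl ether is inert to aqueous HCl and the acidic medium avoids air oxidation of the flavonol anion.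

Step 5
Reactants: 7 rhamnocitrin; 8 benzyl bromide
Product: 9 3-(benzyloxy)-2-[4-(benzyloxy)phenyl]-5-hydroxy-7-methoxy-4H-chromen-4-one
Conditions: BnBr (2.3 equiv), K2CO3 (3 equiv), DMF, rt to 40 °C
Reagents that add atoms: benzyl bromide, BrCc1ccccc1
Why: Williamson etherification alkylates the 3- and 4'-hydroxyls, whereas the 5-OH, held in a strong hydrogen bond to the C4 carbonyl, is far less nucleophilic and should stay free with a small excess of halide at mild temperature.

Step 6
Reactants: 9 3,4'-di-O-benzyl-7-O-methylkaempferol; 10 N-bromosuccinimide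
Product: 11 3-(benzyloxy)-2-[4-(benzyloxy)phenyl]-6,8-dibromo-5-hydroxy-7-methoxy-4H-chromen-4-one
Conditions: NBS (2.1 equiv), DMF, 0 °C to rt, dark
Reagents that add atoms: N-bromosuccinimide, O=C1CCC(=O)N1Br
Why: Electrophilic aromatic bromination goes to C6 and C8, the only free ring A carbons and both activated ortho/para by the 5-OH and 7-OMe; ring B, a single alkoxy arene conjugated to the enone, and the benzylic CH2 groups should not react under ionic conditions without light.

Step 7
Reactants: 11 6,8-dibromo-3,4'-di-O-benzyl-7-O-methylkaempferol; 12 sodium methoxide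
Product: 13 3-(benzyloxy)-2-[4-(benzyloxy)phenyl]-5-hydroxy-6,7,8-trimethoxy-4H-chromen-4-one
Conditions: NaOMe (30% in MeOH, 15 equiv), CuBr (0.5 equiv), dry degassed DMF, 110 °C, Ar; then 1 M aq. HCl
Reagents that add atoms: sodium methoxide, C[O-].[Na+]
Why: NaOMe first converts the 5-OH into its phenoxide and CuBr into a methoxycuprate; oxidative addition of each aryl C–Br bond to monovalent copper gives a trivalent aryl copper methoxide, and reductive elimination forms the C6–OMe and C8–OMe bonds and returns monovalent copper. The closest known reaction type is the Ullmann-type ether synthesis (copper-mediated methanolysis of bromoarenes), which is established for 6,8-dibromo-5,7-dioxygenated flavones. No ring is closed and no stereocenter is created. The step needs ipso substitution at both carbons without hydrodebromination: the sites are fixed by the bromines installed in step 6, the ortho oxygens (5-phenoxide with the C4 carbonyl at C6, O1 and 7-OMe at C8) can hold copper next to each C–Br bond, and a large excess of dry, oxygen-free methoxide should keep methoxide transfer faster than reduction. Benzyl and methyl ethers are inert to NaOMe, and the acidic work-up returns the chelated 5-OH.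

Step 8
Reactants: 13 3,4'-di-O-benzyl-5-hydroxy-6,7,8-trimethoxyflavonol
Product: 14 3,5-dihydroxy-2-(4-hydroxyphenyl)-6,7,8-trimethoxy-4H-chromen-4-one (3,5,4'-trihydroxy-6,7,8-trimethoxyflavone, target)
Conditions: H2 (1 atm), 10% Pd/C, EtOAc/MeOH, rt
Reagents that add atoms: none
Why: Heterogeneous catalytic hydrogenolysis cleaves both benzylic C–O bonds, while the aryl methyl ethers and the conjugated C2=C3 bond of the chromone should be untouched at atmospheric pressure and room temperature.

Compound list
1 | kaempferol | O=c1c(O)c(-c2ccc(O)cc2)oc2cc(O)cc(O)c12 | starting material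
2 | acetic anhydride | CC(=O)OC(C)=O | starting material
3 | 3,5,7-triacetoxy-2-(4-acetoxyphenyl)-4H-chromen-4-one | CC(=O)Oc1ccc(-c2oc3cc(OC(C)=O)cc(OC(C)=O)c3c(=O)c2OC(C)=O)cc1 | intermediate
4 | 3,5-diacetoxy-2-(4-acetoxyphenyl)-7-hydroxy-4H-chromen-4-one | CC(=O)Oc1ccc(-c2oc3cc(O)cc(OC(C)=O)c3c(=O)c2OC(C)=O)cc1 | intermediate
5 | iodomethane | CI | starting material
6 | 3,5-diacetoxy-2-(4-acetoxyphenyl)-7-methoxy-4H-chromen-4-one | CC(=O)Oc1ccc(-c2oc3cc(OC)cc(OC(C)=O)c3c(=O)c2OC(C)=O)cc1 | intermediate
7 | 3,5-dihydroxy-2-(4-hydroxyphenyl)-7-methoxy-4H-chromen-4-one (rhamnocitrin) | COc1cc(O)c2c(=O)c(O)c(-c3ccc(O)cc3)oc2c1 | intermediate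
8 | benzyl bromide | BrCc1ccccc1 | starting material
9 | 3-(benzyloxy)-2-[4-(benzyloxy)phenyl]-5-hydroxy-7-methoxy-4H-chromen-4-one | COc1cc(O)c2c(=O)c(OCc3ccccc3)c(-c3ccc(OCc4ccccc4)cc3)oc2c1 | intermediate
10 | N-bromosuccinimide | O=C1CCC(=O)N1Br | starting material
11 | 3-(benzyloxy)-2-[4-(benzyloxy)phenyl]-6,8-dibromo-5-hydroxy-7-methoxy-4H-chromen-4-one | COc1c(Br)c(O)c2c(=O)c(OCc3ccccc3)c(-c3ccc(OCc4ccccc4)cc3)oc2c1Br | intermediate
12 | sodium methoxide | C[O-].[Na+] | starting material
13 | 3-(benzyloxy)-2-[4-(benzyloxy)phenyl]-5-hydroxy-6,7,8-trimethoxy-4H-chromen-4-one | COc1c(OC)c(O)c2c(=O)c(OCc3ccccc3)c(-c3ccc(OCc4ccccc4)cc3)oc2c1OC | intermediate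
14 | 3,5-dihydroxy-2-(4-hydroxyphenyl)-6,7,8-trimethoxy-4H-chromen-4-one | COc1c(OC)c(O)c2c(=O)c(O)c(-c3ccc(O)cc3)oc2c1OC | target

Total step count: 8
Longest linear sequence: 8 steps (kaempferol 1 to target 14)

Steps most likely to fail

Step 7. The risk is reductive loss of bromine in competition with C–O bond formation, or stalling after the first substitution because the substrate reacts as an electron-rich phenoxide. The fallback sets out from 11. The 5-OH would be capped with benzyl bromide 8 (K2CO3, DMF, 70 °C) to give 3,5-bis(benzyloxy)-2-[4-(benzyloxy)phenyl]-6,8-dibromo-7-methoxy-4H-chromen-4-one F1, which cannot form a phenoxide. A palladium-catalysed C–O cross-coupling with methanol (Pd2(dba)3 as zerovalent palladium source, tBuBrettPhos, Cs2CO3, MeOH/toluene, 80 °C) would then give 3,5-bis(benzyloxy)-2-[4-(benzyloxy)phenyl]-6,7,8-trimethoxy-4H-chromen-4-one F2. Here the bulky biaryl phosphine drives C–O reductive elimination from divalent palladium ahead of β-hydride elimination. Hydrogenolysis of all three benzyl ethers under the conditions of step 8 comes back to the route at 14.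

Step 2. The risk is loss of regioselectivity in the thiolysis (removal of a second ester, most likely at O4') or acetyl migration while the partially acylated phenol is isolated. The fallback sets out from 3 and replaces the 7-acetoxy group directly in one pot with iodomethane 5 and anhydrous K2CO3 in refluxing dry acetone. The most labile 7-acetate is cleaved by carbonate and the phenoxide is methylated as it forms, so no free phenol accumulates. It comes back to the route at 6 and makes no new compound (F0).

Step 3. The risk is base-induced acetyl transfer between phenolic oxygens, or partial deacetylation under carbonate, which would scramble the site of methylation. The fallback sets out from 4 and uses a Mitsunobu etherification with methanol (PPh3, DIAD, MeOH, THF, 0 °C to rt). This runs under neutral conditions with no free phenoxide or carbonate. It comes back to the route at 6 and makes no new compound (F0).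

Further compounds
F1 | step 7 | 3,5-bis(benzyloxy)-2-[4-(benzyloxy)phenyl]-6,8-dibromo-7-methoxy-4H-chromen-4-one | COc1c(Br)c(OCc2ccccc2)c2c(=O)c(OCc3ccccc3)c(-c3ccc(OCc4ccccc4)cc3)oc2c1Br
F2 | step 7 | 3,5-bis(benzyloxy)-2-[4-(benzyloxy)phenyl]-6,7,8-trimethoxy-4H-chromen-4-one | COc1c(OC)c(OCc2ccccc2)c2c(=O)c(OCc3ccccc3)c(-c3ccc(OCc4ccccc4)cc3)oc2c1OC
F0 | step 2 | none | none
F0 | step 3 | none | none
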